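## The problem

Compound 21 is a bis-chromone. A 2-isopropyl-8-methoxychromone (chromone A) is joined at C5, through one methylene, to C2 of a 7-hydroxy-5-(2-oxopropyl)chromone (chromone B). There are no stereocentres, so every difficulty is one of regiochemistry and chemoselectivity.

- **Ring B substitution.** The benzene ring of chromone B is 1,2,3,5-tetrasubstituted, with the C4 carbonyl carbon wedged between the ring oxygen at C8a and the 2-oxopropyl arm at C5. Electrophilic substitution on a resorcinol does not give this pattern cleanly.
- **Oxygen differentiation.** O1 and the C7 hydroxyl must end in different roles. The C8 methoxy group of chromone A forbids any late global demethylation.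
- **Latent aldol.** The C4 carbonyl and the side-chain ketone are 1,5-related. Until the pyranone is closed, this aryl methyl ketone / benzyl methyl ketone pair can condense to a naphthol under base or acid.
- **Acidic linker.** The linking CH2 lies between an arene and an acyl carbon in every arylacetyl building block, so it is the most acidic carbon present when the link is forged.
- **Fragile pyranones.** Both pyranones accept hard nucleophiles at C2 and can be hydrogenated, so the end game is limited to brief hydrogenolysis and mild acid.
- **Enabling feature.** C4a and C5 of ring B carry, on adjacent ring atoms, an acyl carbon and a CH2C(O)CH3 group. These are the two halves of pentane-2,4-dione, so the C4a–C4 and C5–CH2 bonds can be formed together across an aryne bond, with the C8a oxygen steering the regiochemistry.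

## Retrosynthesis

**21 to 19.** The O1–C2 bond of chromone B is cut, the side-chain ketone is returned to a dioxolane and both ring B oxygens to benzyl ethers. This leads through hydroxy diketone 20 to the protected 1,3-diketone 19. Closing chromone B last keeps the 1,5-dicarbonyl pair masked until the pyranone exists. Only the oxygen ortho to the acyl carbon can reach the diketone, so both benzyl ethers may fall together and the C7 hydroxyl needs no separate protection. The forward step needs hydrogenolysis that spares two pyranones, and acid that closes the ring no later than it unmasks the ketone.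

**19 to 12 and 18.** The bond between the acetyl methyl carbon of ring B and the linker acyl carbon (C3–C2 of chromone B) is cut, giving methyl ketone 12 and arylacetic ester 18 for a crossed Claisen condensation. The neighbouring option, O-acylation of a free ortho phenol followed by O-to-C acyl shift (Baker–Venkataraman), was set aside for two reasons. An aryl ester of an arylacetic acid is more acidic at its own α-carbon than the ketone methyl, so base would favour aldol closure to a 3-aryl-4-methylcoumarin or loss of a ketene. It would also require the two phenols to be told apart. With the ortho oxygen still benzylated neither problem arises. The cut gives two halves of similar size. The forward step must make the ketone enolate attack the ester although the ester's benzylic position is the stronger carbon acid.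

**12 to 11.** The dioxolane of 12 is traced back to diketone 11. The mask is needed because 11 would otherwise enolise at the benzyl methyl ketone and condense onto the aryl ketone during the Claisen step. The forward reaction must ketalise the unhindered dialkyl ketone and leave the di-ortho-substituted aryl ketone.

**11 to 7 and 8.** The C4a–C(acetyl) and C5–CH2 bonds are cut together, returning pentane-2,4-dione 8 and the aryne from silyl triflate 7. The alternatives are Friedel–Crafts acetylation of a 3,5-dioxygenated phenylacetone or ortho-metalation routes. These install the two carbon groups one at a time and struggle with the crowded position between oxygen and the side arm. The aryne cut installs both groups in one operation on a precursor with a single directing oxygen next to the reactive bond. The forward step needs addition of the enolate carbon meta to that oxygen, ring closure of the aryl anion onto a carbonyl, and fragmentation.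

**7 to 1.** The C–Si and O–S bonds are cut, leading through silyl carbamate 5 and carbamate 2 to the symmetrical phenol 1. Both positions ortho to the carbamate are equivalent and each is also ortho to a benzyloxy group, so directed lithiation has only one outcome.

**18 to 13 and 14.** In chromone A the C4–C4a bond (Friedel–Crafts acylation) and the O1–C2 bond (oxa-Michael addition) are cut, via acid 17 and diacid 16, to 3-hydroxy-4-methoxyphenylacetic acid 13 and ynoate 14. Making the aryl–O–C2 bond first means only a chromone, never a coumarin, can form. Of the two positions ortho to the ether oxygen one carries the methoxy group, so ring closure has one possible site, and it places the acetic acid arm at C5 and the methoxy group at C8.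

## Roads not taken

**Alternative 1:** The cut is the C4a–C5 bond, which unravels the benzene ring of chromone B into a 4-pyranone bearing a dioxopentyl chain, 8-methoxy-5-{[6-[5-(2-methyl-1,3-dioxolan-2-yl)-2,4-dioxopentyl]-4-oxo-4H-pyran-2-yl]methyl}-2-(propan-2-yl)-4H-chromen-4-one A2. In the forward direction mild base would let the pyranone carbon that becomes C4a add to the chain ketone that becomes C5. Dehydration and enolisation would then give A1, the dioxolane of 21, one hydrolysis from the target.

- Merits: it mirrors the polyketide origin, needs only one protecting group, and ends almost at the target.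
- Weak points: in A2 the pyranone carbon is the least nucleophilic of several carbon acids. The chain methylene between the two ketones and the CH2 linking the pyranone to chromone A are both more acidic, and base can also open the pyranone and let the polyketone fold in other ways. Building A2 is a problem of the same kind, since lateral metalation of a 2,6-dialkylpyranone would occur at the doubly activated linker CH2 and not at the carbon to be extended.
- Comparison: if the fold went as wished this road would be shorter and lighter in protecting groups than the chosen plan, and that must be conceded. The chosen plan offers instead a ring B whose substitution is fixed by covalent structure from a symmetrical phenol, at the price of three steps to the aryne precursor and a benzyl/dioxolane protecting scheme.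

**Alternative 2:** The cut is made in chromone A, whose 1,3-dicarbonyl is hidden as an isoxazole. 2-Methylpropanenitrile oxide A5, generated in the flask, would add to aryl alkyne A4 (which already carries protected chromone B) to give the 5-aryl-3-isopropylisoxazole A3. Reductive N–O cleavage and acid would then close the pyranone.

- Merits: the cycloaddition is neutral and reliably gives the 3,5-disubstituted isoxazole, and no electrophilic substitution at a crowded arene position is needed. In that respect it is more secure than step 7 of the chosen route.
- Weak points: the key step is spent on the easier heterocycle, and the ring B problem is left unsolved inside A4. A4 needs an ethynyl group between an oxygen and the benzylic arm on a contiguously tetrasubstituted ring. The whole of chromone B must then survive a linear sequence, including reductive N–O cleavage next to two pyranones.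
- Comparison: the chosen plan makes chromone A in three steps from 13 and couples it late. It offers brevity and convergence, and accepts a Friedel–Crafts closure that is less certain than the isoxazole unmasking.

**Alternative 3:** Here the benzene ring of chromone A is built de novo. 3-Acetyl-4-[(benzyloxy)methyl]-2H-pyran-2-one A7 would add 1,1,2-trimethoxyethene A8 across C3 and C6. Decarboxylative retro-cycloaddition and elimination of one methoxy group would give 1-[6-(benzyloxymethyl)-2,3-dimethoxyphenyl]ethan-1-one A6.

- Merits: the acetyl group, both oxygens and the C5 arm are placed unambiguously by the polarity of the two partners, with no substitution chemistry on a crowded arene. That is better than the chosen route's reliance on a single free ortho position.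
- Weak points: A7 must itself be made. A6 then needs selective demethylation next to the acetyl group, condensation with an isobutyrate and cyclisation, debenzylation, and a one-carbon homologation of the arm before it can be coupled. None of this addresses ring B.
- Comparison: the substitution pattern of ring A is already present in commercial 13, so the chosen plan reaches ester 18 in three steps, which outweighs the regiochemical certainty of the pyrone route.

Key step: step 4

Remark on the chemistry: the enol ethers 15 and 16 are written without double-bond geometry because both isomers should converge in the acidic cyclisation. Intermediate 10 is a transient mixture of diastereomers, and 20 is written as the open diketone although it will exist largely as enol and cyclic hemiketal.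

## Route

Step 1
Reactants: 1 3,5-bis(benzyloxy)phenol
Product: 2 3,5-bis(benzyloxy)phenyl N-(propan-2-yl)carbamate
Conditions: i-PrNCO, Et3N (cat.), CH2Cl2, rt
Reagents that add atoms: isopropyl isocyanate, CC(C)N=C=O
Why: Amine-catalysed addition of the phenol to the isocyanate gives the N-monoalkyl carbamate, a strong director for ortho-lithiation that can later be removed under mild E1cB conditions.

Step 2
Reactants: 2 3,5-bis(benzyloxy)phenyl N-(propan-2-yl)carbamate
Product: 5 3,5-bis(benzyloxy)-2-(trimethylsilyl)phenyl N-(propan-2-yl)carbamate, via N-silyl carbamate 3 (not isolated), via N-silyl C-silyl carbamate 4 (not isolated)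
Conditions: TBSOTf, TMEDA, Et2O, 0 °C to rt; n-BuLi, TMEDA, −78 °C; TMSCl, −78 °C to rt; aq. NaHSO4
Reagents that add atoms: chlorotrimethylsilane, C[Si](C)(C)Cl
Why: In situ N-silylation masks the N–H, and carbamate-directed ortho-metalation then occurs at the position activated by both the carbamate and a benzyloxy group (the two ortho positions are equivalent); TMSCl traps the aryllithium and the acidic work-up removes the N-silyl group, while the position between the two weaker ether directors should not compete.

Step 3
Reactants: 5 3,5-bis(benzyloxy)-2-(trimethylsilyl)phenyl N-(propan-2-yl)carbamate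
Product: 7 3,5-bis(benzyloxy)-2-(trimethylsilyl)phenyl trifluoromethanesulfonate, via silylphenol 6 (not isolated)
Conditions: DBU, Et2NH, MeCN, 40 °C; then PhNTf2, rt
Reagents that add atoms: N-phenylbis(trifluoromethanesulfonimide), O=S(=O)(N(c1ccccc1)S(=O)(=O)C(F)(F)F)C(F)(F)F
Why: DBU removes the carbamate N–H and E1cB loss of the isocyanate (scavenged by diethylamine as a urea) frees the phenoxide, which is triflated in the same flask; the mild, non-aqueous conditions should spare the crowded aryl–silicon bond.

Step 4
Reactants: 7 3,5-bis(benzyloxy)-2-(trimethylsilyl)phenyl trifluoromethanesulfonate; 8 pentane-2,4-dione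
Product: 11 1-[2-acetyl-3,5-bis(benzyloxy)phenyl]propan-2-one, via aryne 9 (not isolated), via benzocyclobutenoxide 10 (not isolated)
Conditions: 8 (1.2 equiv), CsF (2.5 equiv), MeCN, 60 °C
Reagents that add atoms: none
Why: Fluoride attacks silicon of 7 and the aryl anion expels triflate to give aryne 9, while CsF also forms the enolate of 8. The enolate adds through carbon to the aryne carbon remote from the flanking benzyloxy group (future C5), where the distorted aryne is most electrophilic, and the resulting aryl anion at the future C4a is stabilised inductively by the adjacent oxygen. This anion adds to one ketone carbonyl in a 4-exo-trig closure to give benzocyclobutenoxide 10, whose strained ring fragments in a retro-aldol sense to a stabilised enolate, leaving the acetyl group on C4a and the 2-oxopropyl arm on C5; the four-membered ring is transient and 11 contains no new ring. The closest known reaction type is the fluoride-triggered acyl-alkylation of arynes from 2-silylaryl triflates with β-keto esters and β-diketones, a formal insertion into the α C–C bond. No stereocentre is formed in 11, and the two centres of 10 are destroyed on fragmentation. The selectivity required is regiochemical and is secured by the benzyloxy group next to the aryne bond; because 8 is symmetrical, either carbonyl gives the same product. Protonation of the aryl anion (plain α-arylation) and base-induced aldol condensation of 11 are the foreseeable diversions, to be countered by only a small excess of 8, moderate temperature and work-up as soon as 7 is consumed.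

Step 5
Reactants: 11 1-[2-acetyl-3,5-bis(benzyloxy)phenyl]propan-2-one
Product: 12 1-[2,4-bis(benzyloxy)-6-[(2-methyl-1,3-dioxolan-2-yl)methyl]phenyl]ethan-1-one
Conditions: TMSOCH2CH2OTMS, TMSOTf (cat.), CH2Cl2, −78 to −20 °C; pyridine quench
Reagents that add atoms: 1,2-bis(trimethylsilyloxy)ethane, C[Si](C)(C)OCCO[Si](C)(C)C
Why: Noyori ketalisation under aprotic, low-temperature conditions should select the unhindered dialkyl ketone over the di-ortho-substituted, conjugated aryl ketone, and the absence of protic acid and heat disfavours aldol or benzopyrylium formation from the 1,5-diketone.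

Step 6
Reactants: 13 (3-hydroxy-4-methoxyphenyl)acetic acid; 14 methyl 4-methylpent-2-ynoate
Product: 16 3-[5-(carboxymethyl)-2-methoxyphenoxy]-4-methylpent-2-enoic acid, via monoester 15 (not isolated)
Conditions: K2CO3 (3 equiv), DMF, 70 °C; then aq. KOH, 50 °C; HCl work-up
Reagents that add atoms: potassium hydroxide, [K+].[OH-]
Why: The phenoxide, a far better Michael donor than the carboxylate, adds to the β-carbon of the ynoate (oxa-Michael addition) and fixes the aryl–O–C2 connectivity of chromone A; saponification in the same flask gives the diacid, whose double-bond geometry is of no consequence for the next step.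

Step 7
Reactants: 16 3-[5-(carboxymethyl)-2-methoxyphenoxy]-4-methylpent-2-enoic acid
Product: 17 [8-methoxy-4-oxo-2-(propan-2-yl)-4H-chromen-5-yl]acetic acid
Conditions: P2O5 (7.7 wt%) in MeSO3H (Eaton's reagent), dilute, 50 °C
Reagents that add atoms: none
Why: Intramolecular Friedel–Crafts acylation of a β-aryloxyacrylic acid is a classical chromone closure (6-membered ring, acylium onto the position ortho to the ether oxygen); the other ortho position carries the methoxy group, so only the 5,8-disubstituted chromone can form, and the E and Z enol ethers interconvert through the protonated form in the strong acid.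

Step 8
Reactants: 17 [8-methoxy-4-oxo-2-(propan-2-yl)-4H-chromen-5-yl]acetic acid
Product: 18 methyl [8-methoxy-4-oxo-2-(propan-2-yl)-4H-chromen-5-yl]acetate
Conditions: MeOH, H2SO4 (cat.), reflux
Reagents that add atoms: methanol, CO
Why: Fischer esterification of an unhindered arylacetic acid; the vinylogous-ester carbonyl of the chromone is inert to acidic methanol.

Step 9
Reactants: 12 1-[2,4-bis(benzyloxy)-6-[(2-methyl-1,3-dioxolan-2-yl)methyl]phenyl]ethan-1-one; 18 methyl [8-methoxy-4-oxo-2-(propan-2-yl)-4H-chromen-5-yl]acetate
Product: 19 1-[2,4-bis(benzyloxy)-6-[(2-methyl-1,3-dioxolan-2-yl)methyl]phenyl]-4-[8-methoxy-4-oxo-2-(propan-2-yl)-4H-chromen-5-yl]butane-1,3-dione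
Conditions: KOt-Bu (2 equiv), THF, 0 °C to rt; aq. NH4Cl
Reagents that add atoms: none
Why: Crossed Claisen condensation under equilibrating alkoxide conditions: the enolate of 18 is the more populated but is hindered at carbon by the peri carbonyl of the chromone, whereas the unhindered methyl-ketone enolate of 12 attacks the unhindered ester carbonyl, and the reaction is pulled forward by deprotonation of the β-diketone; the benzylated ortho oxygen excludes coumarin formation and the dioxolane excludes aldol condensation.

Step 10
Reactants: 19 1-[2,4-bis(benzyloxy)-6-[(2-methyl-1,3-dioxolan-2-yl)methyl]phenyl]-4-[8-methoxy-4-oxo-2-(propan-2-yl)-4H-chromen-5-yl]butane-1,3-dione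
Product: 21 5-{[7-hydroxy-4-oxo-5-(2-oxopropyl)-4H-chromen-2-yl]methyl}-8-methoxy-2-(propan-2-yl)-4H-chromen-4-one, via hydroxy diketone 20 (not isolated)
Conditions: H2 (1 atm), 10% Pd/C, THF–MeOH, rt; filter; HCl (cat.), rt; then 2 M aq. HCl, 45 °C
Reagents that add atoms: water, O
Why: Hydrogenolysis of the two aryl benzyl ethers is fast relative to reduction of the pyranone of chromone A; the freed ortho hydroxyl adds to the distal diketone carbonyl and acid-catalysed cyclodehydration (6-membered ring, the standard closure of an o-hydroxyaryl 1,3-diketone) gives chromone B before aqueous acid hydrolyses the dioxolane, while the C7 hydroxyl has no carbonyl within reach and stays free.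

## Compound list

1 | 3,5-bis(benzyloxy)phenol | Oc1cc(OCc2ccccc2)cc(OCc2ccccc2)c1 | starting material
2 | 3,5-bis(benzyloxy)phenyl N-(propan-2-yl)carbamate | CC(C)NC(=O)Oc1cc(OCc2ccccc2)cc(OCc2ccccc2)c1 | intermediate
3 | 3,5-bis(benzyloxy)phenyl N-(tert-butyldimethylsilyl)-N-(propan-2-yl)carbamate | CC(C)N(C(=O)Oc1cc(OCc2ccccc2)cc(OCc2ccccc2)c1)[Si](C)(C)C(C)(C)C | intermediate (not isolated)
4 | 3,5-bis(benzyloxy)-2-(trimethylsilyl)phenyl N-(tert-butyldimethylsilyl)-N-(propan-2-yl)carbamate | CC(C)N(C(=O)Oc1cc(OCc2ccccc2)cc(OCc2ccccc2)c1[Si](C)(C)C)[Si](C)(C)C(C)(C)C | intermediate (not isolated)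
5 | 3,5-bis(benzyloxy)-2-(trimethylsilyl)phenyl N-(propan-2-yl)carbamate | CC(C)NC(=O)Oc1cc(OCc2ccccc2)cc(OCc2ccccc2)c1[Si](C)(C)C | intermediate
6 | 3,5-bis(benzyloxy)-2-(trimethylsilyl)phenol | C[Si](C)(C)c1c(O)cc(OCc2ccccc2)cc1OCc1ccccc1 | intermediate (not isolated)
7 | 3,5-bis(benzyloxy)-2-(trimethylsilyl)phenyl trifluoromethanesulfonate | C[Si](C)(C)c1c(OCc2ccccc2)cc(OCc2ccccc2)cc1OS(=O)(=O)C(F)(F)F | intermediate
8 | pentane-2,4-dione | CC(=O)CC(C)=O | starting material
9 | 3,5-bis(benzyloxy)benzyne (1,2-didehydro-3,5-bis(benzyloxy)benzene) | C1#CC(OCc2ccccc2)=CC(OCc2ccccc2)=C1 | intermediate (not isolated)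
10 | 1-[2,4-bis(benzyloxy)-8-hydroxy-8-methylbicyclo[4.2.0]octa-1,3,5-trien-7-yl]ethan-1-one, present as its caesium alkoxide; transient mixture of diastereomers | CC(=O)C1c2cc(OCc3ccccc3)cc(OCc3ccccc3)c2C1(C)O | intermediate (not isolated)
11 | 1-[2-acetyl-3,5-bis(benzyloxy)phenyl]propan-2-one | CC(=O)Cc1cc(OCc2ccccc2)cc(OCc2ccccc2)c1C(C)=O | intermediate
12 | 1-[2,4-bis(benzyloxy)-6-[(2-methyl-1,3-dioxolan-2-yl)methyl]phenyl]ethan-1-one | CC(=O)c1c(CC2(C)OCCO2)cc(OCc2ccccc2)cc1OCc1ccccc1 | intermediate
13 | (3-hydroxy-4-methoxyphenyl)acetic acid | COc1ccc(CC(=O)O)cc1O | starting material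
14 | methyl 4-methylpent-2-ynoate | CC(C)C#CC(=O)OC | starting material
15 | {4-methoxy-3-[(1-methoxy-4-methyl-1-oxopent-2-en-3-yl)oxy]phenyl}acetic acid (E/Z mixture) | COC(=O)C=C(Oc1cc(CC(=O)O)ccc1OC)C(C)C | intermediate (not isolated)
16 | 3-[5-(carboxymethyl)-2-methoxyphenoxy]-4-methylpent-2-enoic acid (E/Z mixture) | OC(=O)C=C(Oc1cc(CC(=O)O)ccc1OC)C(C)C | intermediate
17 | [8-methoxy-4-oxo-2-(propan-2-yl)-4H-chromen-5-yl]acetic acid | COc1ccc(CC(=O)O)c2c(=O)cc(C(C)C)oc12 | intermediate
18 | methyl [8-methoxy-4-oxo-2-(propan-2-yl)-4H-chromen-5-yl]acetate | COC(=O)Cc1ccc(OC)c2oc(C(C)C)cc(=O)c12 | intermediate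
19 | 1-[2,4-bis(benzyloxy)-6-[(2-methyl-1,3-dioxolan-2-yl)methyl]phenyl]-4-[8-methoxy-4-oxo-2-(propan-2-yl)-4H-chromen-5-yl]butane-1,3-dione | COc1ccc(CC(=O)CC(=O)c2c(CC3(C)OCCO3)cc(OCc3ccccc3)cc2OCc2ccccc2)c2c(=O)cc(C(C)C)oc12 | intermediate
20 | 1-[2,4-dihydroxy-6-[(2-methyl-1,3-dioxolan-2-yl)methyl]phenyl]-4-[8-methoxy-4-oxo-2-(propan-2-yl)-4H-chromen-5-yl]butane-1,3-dione | COc1ccc(CC(=O)CC(=O)c2c(CC3(C)OCCO3)cc(O)cc2O)c2c(=O)cc(C(C)C)oc12 | intermediate (not isolated)
21 | 5-{[7-hydroxy-4-oxo-5-(2-oxopropyl)-4H-chromen-2-yl]methyl}-8-methoxy-2-(propan-2-yl)-4H-chromen-4-one | COc1ccc(Cc2cc(=O)c3c(CC(C)=O)cc(O)cc3o2)c2c(=O)cc(C(C)C)oc12 | target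

## Step count and risks

Total: 10 steps. Longest linear sequence: 7 steps (steps 1, 2, 3, 4, 5, 9, 10, from 1 to 21). The chromone A branch (steps 6 to 8) joins at step 9.

**Step 4 (key step).** The most likely failure is over-reaction. The newly formed 1,5-diketone can enolise under the fluoride conditions and condense to a naphthol, and the acidic diketone can protonate the aryl anion before it closes onto the carbonyl. Fallback, from 7 back to 11: the aryne is inserted instead into methyl 3-oxobutanoate under the same fluoride conditions. The product, methyl [2-acetyl-3,5-bis(benzyloxy)phenyl]acetate F1, has an ester arm that is a much poorer aldol partner. Saponification with LiOH gives [2-acetyl-3,5-bis(benzyloxy)phenyl]acetic acid F2. Activation with carbonyldiimidazole and C-acylation of Meldrum's acid gives 5-{[2-acetyl-3,5-bis(benzyloxy)phenyl]acetyl}-2,2-dimethyl-1,3-dioxane-4,6-dione F3. Hydrolysis and double decarboxylation in hot aqueous acetic acid turn the acyl group into the methyl ketone and rejoin the route at 11.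

**Step 9.** Proton transfer to the more acidic benzylic position of 18 may outrun C–C bond formation, so that the ester is parked as its enolate or condenses with itself. Conjugate addition of an enolate to the pyranone of chromone A is a second possible diversion. Fallback, from 12 and 17 back to 19: acid 17 is converted with oxalyl chloride and catalytic DMF into [8-methoxy-4-oxo-2-(propan-2-yl)-4H-chromen-5-yl]acetyl chloride F4. This is added at −78 °C to the preformed lithium enolate of 12 (LiN(SiMe3)2, THF; two equivalents of enolate per acid chloride, the second serving as base, the excess ketone being recovered). Kinetic, irreversible C-acylation replaces the equilibrium condensation and gives 19.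

**Step 7.** The ring must close at a position flanked on both sides. Meanwhile the free arylacetic acid can be activated by the same medium and acylate another molecule, and the aryl enol ether can be cleaved by strong acid. Fallback, from 13 back to 18: 13 is esterified (MeOH, H2SO4) to methyl (3-hydroxy-4-methoxyphenyl)acetate F5. This is added (K2CO3, DMF) to tert-butyl 4-methylpent-2-ynoate F6, made from 3-methylbut-1-yne by lithiation and trapping with Boc2O. The adduct is tert-butyl 3-[2-methoxy-5-(2-methoxy-2-oxoethyl)phenoxy]-4-methylpent-2-enoate F7. Trifluoroacetic acid removes only the tert-butyl group to give 3-[2-methoxy-5-(2-methoxy-2-oxoethyl)phenoxy]-4-methylpent-2-enoic acid F8. With the arylacetic acid blocked as its ester, cyclisation in Eaton's reagent gives 18 directly and step 8 is no longer needed.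

**Step 2.** Deprotonation at the benzylic CH2 of a benzyl ether, followed by [1,2]-Wittig rearrangement, may compete with ring lithiation. Fallback, from 1 back to 7: 1 is brominated ortho to the hydroxyl with N-bromosuccinimide in CH2Cl2 at low temperature to give 3,5-bis(benzyloxy)-2-bromophenol F9. O-Silylation with hexamethyldisilazane gives [3,5-bis(benzyloxy)-2-bromophenoxy]trimethylsilane F10. Treatment with n-BuLi at −100 °C effects bromine–lithium exchange, which is faster than benzylic deprotonation, and a 1,3 O-to-C silyl shift (retro-Brook rearrangement) then gives the lithium phenoxide of 6. Tf2O converts it into 7.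

**Step 10.** Partial saturation of a pyranone double bond during hydrogenolysis is possible. So is loss of the dioxolane before chromone B has closed, which would let the diketone methylene condense with the freed ketone. Fallback, from 12 to 21: the benzyl groups are removed before any chromone is present (H2, Pd/C) to give 1-[2,4-dihydroxy-6-[(2-methyl-1,3-dioxolan-2-yl)methyl]phenyl]ethan-1-one F11. Both phenols are protected with chloromethyl methyl ether and NaH as 1-[2,4-bis(methoxymethoxy)-6-[(2-methyl-1,3-dioxolan-2-yl)methyl]phenyl]ethan-1-one F12. Claisen condensation with 18 as in step 9 gives 1-[2,4-bis(methoxymethoxy)-6-[(2-methyl-1,3-dioxolan-2-yl)methyl]phenyl]-4-[8-methoxy-4-oxo-2-(propan-2-yl)-4H-chromen-5-yl]butane-1,3-dione F13. A single treatment with HCl in aqueous methanol removes both acetals, closes chromone B and unmasks the ketone, giving 21 without any hydrogenation in the presence of a pyranone.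

## Further compounds

F1 | step 4 | methyl [2-acetyl-3,5-bis(benzyloxy)phenyl]acetate | COC(=O)Cc1cc(OCc2ccccc2)cc(OCc2ccccc2)c1C(C)=O
F2 | step 4 | [2-acetyl-3,5-bis(benzyloxy)phenyl]acetic acid | OC(=O)Cc1cc(OCc2ccccc2)cc(OCc2ccccc2)c1C(C)=O
F3 | step 4 | 5-{[2-acetyl-3,5-bis(benzyloxy)phenyl]acetyl}-2,2-dimethyl-1,3-dioxane-4,6-dione | CC(=O)c1c(CC(=O)C2C(=O)OC(C)(C)OC2=O)cc(OCc2ccccc2)cc1OCc1ccccc1
F4 | step 9 | [8-methoxy-4-oxo-2-(propan-2-yl)-4H-chromen-5-yl]acetyl chloride | COc1ccc(CC(=O)Cl)c2c(=O)cc(C(C)C)oc12
F5 | step 7 | methyl (3-hydroxy-4-methoxyphenyl)acetate | COC(=O)Cc1ccc(OC)c(O)c1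
F6 | step 7 | tert-butyl 4-methylpent-2-ynoate | CC(C)C#CC(=O)OC(C)(C)C
F7 | step 7 | tert-butyl 3-[2-methoxy-5-(2-methoxy-2-oxoethyl)phenoxy]-4-methylpent-2-enoate | COC(=O)Cc1ccc(OC)c(OC(=CC(=O)OC(C)(C)C)C(C)C)c1
F8 | step 7 | 3-[2-methoxy-5-(2-methoxy-2-oxoethyl)phenoxy]-4-methylpent-2-enoic acid | COC(=O)Cc1ccc(OC)c(OC(=CC(=O)O)C(C)C)c1
F9 | step 2 | 3,5-bis(benzyloxy)-2-bromophenol | Oc1cc(OCc2ccccc2)cc(OCc2ccccc2)c1Br
F10 | step 2 | [3,5-bis(benzyloxy)-2-bromophenoxy]trimethylsilane | C[Si](C)(C)Oc1cc(OCc2ccccc2)cc(OCc2ccccc2)c1Br
F11 | step 10 | 1-[2,4-dihydroxy-6-[(2-methyl-1,3-dioxolan-2-yl)methyl]phenyl]ethan-1-one | CC(=O)c1c(CC2(C)OCCO2)cc(O)cc1O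
F12 | step 10 | 1-[2,4-bis(methoxymethoxy)-6-[(2-methyl-1,3-dioxolan-2-yl)methyl]phenyl]ethan-1-one | CC(=O)c1c(CC2(C)OCCO2)cc(OCOC)cc1OCOC
F13 | step 10 | 1-[2,4-bis(methoxymethoxy)-6-[(2-methyl-1,3-dioxolan-2-yl)methyl]phenyl]-4-[8-methoxy-4-oxo-2-(propan-2-yl)-4H-chromen-5-yl]butane-1,3-dione | COc1ccc(CC(=O)CC(=O)c2c(CC3(C)OCCO3)cc(OCOC)cc2OCOC)c2c(=O)cc(C(C)C)oc12
A1 | alternative 1 | 5-{[7-hydroxy-5-[(2-methyl-1,3-dioxolan-2-yl)methyl]-4-oxo-4H-chromen-2-yl]methyl}-8-methoxy-2-(propan-2-yl)-4H-chromen-4-one | COc1ccc(Cc2cc(=O)c3c(CC4(C)OCCO4)cc(O)cc3o2)c2c(=O)cc(C(C)C)oc12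
A2 | alternative 1 | 8-methoxy-5-{[6-[5-(2-methyl-1,3-dioxolan-2-yl)-2,4-dioxopentyl]-4-oxo-4H-pyran-2-yl]methyl}-2-(propan-2-yl)-4H-chromen-4-one | COc1ccc(Cc2cc(=O)cc(CC(=O)CC(=O)CC3(C)OCCO3)o2)c2c(=O)cc(C(C)C)oc12
A3 | alternative 2 | 2-{[4-methoxy-3-(methoxymethoxy)-2-[3-(propan-2-yl)-1,2-oxazol-5-yl]phenyl]methyl}-7-(methoxymethoxy)-5-[(2-methyl-1,3-dioxolan-2-yl)methyl]-4H-chromen-4-one | COc1ccc(Cc2cc(=O)c3c(CC4(C)OCCO4)cc(OCOC)cc3o2)c(-c2cc(C(C)C)no2)c1OCOC
A4 | alternative 2 | 2-{[2-ethynyl-4-methoxy-3-(methoxymethoxy)phenyl]methyl}-7-(methoxymethoxy)-5-[(2-methyl-1,3-dioxolan-2-yl)methyl]-4H-chromen-4-one | COc1ccc(Cc2cc(=O)c3c(CC4(C)OCCO4)cc(OCOC)cc3o2)c(C#C)c1OCOC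
A5 | alternative 2 | 2-methylpropanenitrile oxide | CC(C)C#[N+][O-]
A6 | alternative 3 | 1-[6-(benzyloxymethyl)-2,3-dimethoxyphenyl]ethan-1-one | CC(=O)c1c(COCc2ccccc2)ccc(OC)c1OC
A7 | alternative 3 | 3-acetyl-4-[(benzyloxy)methyl]-2H-pyran-2-one | CC(=O)c1c(COCc2ccccc2)ccoc1=O
A8 | alternative 3 | 1,1,2-trimethoxyethene | COC=C(OC)OC
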